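**Retrosynthetic overview**

- The target is a linear triaryl diether with no stereocentre. Ring A is 3,5-dihydroxyphenyl. Ring B carries the ring A oxygen at C1, hydroxyls at C2 and C6, and the ring C oxygen at C4. Ring C carries the ether oxygen at C1, hydroxyls at C2, C4 and C6, bromine at C5 and hydrogen at C3.
- The strategy rests on ring C. Its C4 oxygen and C5 bromine sit on neighbouring carbons beside the C6 oxygen, which is the pattern produced when an oxygen nucleophile and a bromine electrophile add across a C4–C5 aryne polarised by a C6 methoxy group. Both bonds are cut together, back to a symmetric 4-chloro-2,6-dimethoxyphenyl silyl ether.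
- Later disconnections: six O–methyl bonds and one O–tert-butyl bond (deprotection), then the ring B C4–O–C1 ring C ether (oxidative copper coupling of the ring C phenol with a ring B boronic acid), then the ring A–ring B ether (same coupling type).
- No ring is constructed; all three benzene rings are purchased. Order: ring C is functionalised (chloride, then aryne oxy-bromination), the A–B ether is made, the B–C ether is made, and the protecting groups are removed.

Key step: step 3

Remark: ring C is numbered as in the target (C1 ether oxygen, C4 oxygen, C5 bromine), so C5 corresponds to locant 3 in the systematic names of 8 and 9. LiTMP and LiOtBu are taken as preformed reagents.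

**Route**

Step 1
Reactants: 1 4-bromo-2,6-dimethoxyphenol
Product: 2 (4-bromo-2,6-dimethoxyphenoxy)tri(propan-2-yl)silane
Conditions: TIPSCl, imidazole, DMF, rt → 40 °C
Reagents that add atoms: chlorotri(propan-2-yl)silane (TIPSCl), CC(C)[Si](Cl)(C(C)C)C(C)C
Why: Imidazole-promoted O-silylation of a phenol is routine, and the bulky silyl ether, which has no ortho hydrogen available for silyl migration, should withstand the organolithium chemistry that follows.

Step 2
Reactants: 2 (4-bromo-2,6-dimethoxyphenoxy)tri(propan-2-yl)silane
Product: 4 (4-chloro-2,6-dimethoxyphenoxy)tri(propan-2-yl)silane, via C4 aryllithium 3 (not isolated)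
Conditions: n-BuLi, THF, −78 °C; inverse addition to C2Cl6, THF, −78 °C → rt
Reagents that add atoms: hexachloroethane, ClC(Cl)(Cl)C(Cl)(Cl)Cl
Why: Bromine–lithium exchange at −78 °C is faster than any deprotonation, and electrophilic chlorination of the aryllithium places chlorine at C4 unambiguously, which direct chlorination of the parent phenol could not guarantee.

Step 3
Reactants: 4 (4-chloro-2,6-dimethoxyphenoxy)tri(propan-2-yl)silane
Product: 8 [3-bromo-4-(tert-butoxy)-2,6-dimethoxyphenoxy]tri(propan-2-yl)silane, via ortho-lithiated chloroarene 5 (not isolated), via C4-C5 aryne 6 (not isolated), via C5 aryllithium 7 (not isolated)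
Conditions: LiTMP (1.1 equiv), THF, −78 °C; cannulated slowly into LiOtBu (6 equiv), THF, −20 → 0 °C; then BrCl2C–CCl2Br, −78 °C → rt
Reagents that add atoms: lithium tert-butoxide, CC(C)(C)O[Li]; 1,2-dibromo-1,1,2,2-tetrachloroethane, BrC(Cl)(Cl)C(Cl)(Cl)Br
Why: Proposed new method: LiTMP removes the hydrogen lying between chlorine and methoxy (C3 and C5 are equivalent, so only aryllithium 5 can form), loss of LiCl on warming gives the C4–C5 aryne 6, lithium tert-butoxide adds to it, and the resulting aryllithium 7 is brominated by halogen transfer from 1,2-dibromotetrachloroethane, so the C4–O and C5–Br bonds are made in one flask. The closest known reaction types are the addition of lithium or magnesium amides and thiolates to arynes with halogen trapping of the aryl metal, and the addition of tert-butoxide to arynes followed by protonation; combining them should be possible because 7 is flanked by two alkoxy groups, is therefore a stabilised and persistent aryllithium, and meets no acid stronger than tetramethylpiperidine before the bromine source arrives. No ring is closed and no stereocentre is created. The step needs regioselective addition across the aryne: the C6 methoxy group polarises the strained bond so that the nucleophile attacks the remote and less hindered C4 (next to C3–H), and the negative charge develops at C5 beside the electron-withdrawing C6–O bond. It also needs tert-butoxide to beat other nucleophiles, which is addressed by complete lithiation at −78 °C before any aryne exists, slow transfer of cold 5 into a large excess of alkoxide, and the steric bulk of LiTMP and of the doubly flanked aryllithiums.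

Step 4
Reactants: 8 [3-bromo-4-(tert-butoxy)-2,6-dimethoxyphenoxy]tri(propan-2-yl)silane
Product: 9 3-bromo-4-(tert-butoxy)-2,6-dimethoxyphenol
Conditions: TBAF, AcOH, THF, 0 °C
Reagents that add atoms: none
Why: Fluoride-mediated desilylation of an aryl silyl ether, buffered with acetic acid so the electron-rich phenoxide is not left exposed, should leave the tert-butyl ether, the methyl ethers and the aryl bromide untouched.

Step 5
Reactants: 1 4-bromo-2,6-dimethoxyphenol; 10 (3,5-dimethoxyphenyl)boronic acid
Product: 11 5-bromo-2-(3,5-dimethoxyphenoxy)-1,3-dimethoxybenzene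
Conditions: Cu(OAc)2 (1 equiv), pyridine, Et3N, 4 Å MS, CH2Cl2, dry air, rt
Reagents that add atoms: none
Why: Chan–Lam–Evans oxidative O-arylation with divalent copper and air as terminal oxidant couples phenols bearing two ortho substituents to arylboronic acids at room temperature and does not engage the aryl bromide.

Step 6
Reactants: 11 5-bromo-2-(3,5-dimethoxyphenoxy)-1,3-dimethoxybenzene
Product: 14 [4-(3,5-dimethoxyphenoxy)-3,5-dimethoxyphenyl]boronic acid, via ring B aryllithium 12 (not isolated), via lithium aryl(triisopropoxy)borate 13 (not isolated)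
Conditions: B(OiPr)3, then n-BuLi, THF/toluene, −78 °C (in situ quench); aq. HCl, 0 °C
Reagents that add atoms: triisopropyl borate, CC(C)OB(OC(C)C)OC(C)C; water, O
Why: Lithiation–borylation by bromine–lithium exchange in the presence of the borate traps the aryllithium before it can migrate to the acidic positions of ring A, and mild acid hydrolysis of the borate should release the boronic acid.

Step 7
Reactants: 9 3-bromo-4-(tert-butoxy)-2,6-dimethoxyphenol; 14 [4-(3,5-dimethoxyphenoxy)-3,5-dimethoxyphenyl]boronic acid
Product: 15 2-bromo-1-(tert-butoxy)-4-[4-(3,5-dimethoxyphenoxy)-3,5-dimethoxyphenoxy]-3,5-dimethoxybenzene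
Conditions: Cu(OAc)2 (1 equiv), pyridine, Et3N, 4 Å MS, CH2Cl2, dry air, rt
Reagents that add atoms: none
Why: A second Chan–Lam–Evans coupling joins the flanked ring C phenol oxygen to C4 of ring B under divalent copper, where no low-valent metal is present to insert into the C5–Br bond, and ortho,ortho-disubstituted halophenols are established partners in this reaction.

Step 8
Reactants: 15 2-bromo-1-(tert-butoxy)-4-[4-(3,5-dimethoxyphenoxy)-3,5-dimethoxyphenoxy]-3,5-dimethoxybenzene
Product: 16 2-bromo-4-[4-(3,5-dimethoxyphenoxy)-3,5-dimethoxyphenoxy]-3,5-dimethoxyphenol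
Conditions: TFA, Et3SiH (10 equiv), CH2Cl2, 0 °C
Reagents that add atoms: none
Why: Acidolysis of the aryl tert-butyl ether is fast in TFA while methyl and diaryl ethers are stable, and excess triethylsilane should reduce the tert-butyl cation to isobutane before it can alkylate the electron-rich ring A.

Step 9
Reactants: 16 2-bromo-4-[4-(3,5-dimethoxyphenoxy)-3,5-dimethoxyphenoxy]-3,5-dimethoxyphenol
Product: 17 2-bromo-4-[4-(3,5-dihydroxyphenoxy)-3,5-dihydroxyphenoxy]benzene-1,3,5-triol (CNP0039507.0)
Conditions: BBr3 (excess), CH2Cl2, −78 °C → rt; MeOH then H2O, 0 °C, argon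
Reagents that add atoms: none
Why: Exhaustive Lewis-acid demethylation with BBr3 cleaves the six aryl methyl ethers by bromide attack on the boron-complexed methyl groups, while the diaryl ether bonds and the aryl bromide are inert, which is the usual last step to polyphenolic diaryl ethers.

**Compound list**

1 | 4-bromo-2,6-dimethoxyphenol | COc1cc(Br)cc(OC)c1O | starting material
2 | (4-bromo-2,6-dimethoxyphenoxy)tri(propan-2-yl)silane | COc1cc(Br)cc(OC)c1O[Si](C(C)C)(C(C)C)C(C)C | intermediate
3 | [3,5-dimethoxy-4-(triisopropylsilyloxy)phenyl]lithium | [Li]c1cc(OC)c(O[Si](C(C)C)(C(C)C)C(C)C)c(OC)c1 | intermediate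
4 | (4-chloro-2,6-dimethoxyphenoxy)tri(propan-2-yl)silane | COc1cc(Cl)cc(OC)c1O[Si](C(C)C)(C(C)C)C(C)C | intermediate
5 | [6-chloro-2,4-dimethoxy-3-(triisopropylsilyloxy)phenyl]lithium | [Li]c1c(Cl)cc(OC)c(O[Si](C(C)C)(C(C)C)C(C)C)c1OC | intermediate
6 | (3,4-didehydro-2,6-dimethoxyphenoxy)tri(propan-2-yl)silane, the C4–C5 aryne of ring C | COC1=CC#CC(OC)=C1O[Si](C(C)C)(C(C)C)C(C)C | intermediate
7 | [6-(tert-butoxy)-2,4-dimethoxy-3-(triisopropylsilyloxy)phenyl]lithium | [Li]c1c(OC(C)(C)C)cc(OC)c(O[Si](C(C)C)(C(C)C)C(C)C)c1OC | intermediate
8 | [3-bromo-4-(tert-butoxy)-2,6-dimethoxyphenoxy]tri(propan-2-yl)silane | COc1cc(OC(C)(C)C)c(Br)c(OC)c1O[Si](C(C)C)(C(C)C)C(C)C | intermediate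
9 | 3-bromo-4-(tert-butoxy)-2,6-dimethoxyphenol | COc1cc(OC(C)(C)C)c(Br)c(OC)c1O | intermediate
10 | (3,5-dimethoxyphenyl)boronic acid | COc1cc(OC)cc(B(O)O)c1 | starting material
11 | 5-bromo-2-(3,5-dimethoxyphenoxy)-1,3-dimethoxybenzene | COc1cc(OC)cc(Oc2c(OC)cc(Br)cc2OC)c1 | intermediate
12 | [4-(3,5-dimethoxyphenoxy)-3,5-dimethoxyphenyl]lithium | [Li]c1cc(OC)c(Oc2cc(OC)cc(OC)c2)c(OC)c1 | intermediate
13 | lithium [4-(3,5-dimethoxyphenoxy)-3,5-dimethoxyphenyl]tri(propan-2-yloxy)borate | [Li+].COc1cc(OC)cc(Oc2c(OC)cc([B-](OC(C)C)(OC(C)C)OC(C)C)cc2OC)c1 | intermediate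
14 | [4-(3,5-dimethoxyphenoxy)-3,5-dimethoxyphenyl]boronic acid | COc1cc(OC)cc(Oc2c(OC)cc(B(O)O)cc2OC)c1 | intermediate
15 | 2-bromo-1-(tert-butoxy)-4-[4-(3,5-dimethoxyphenoxy)-3,5-dimethoxyphenoxy]-3,5-dimethoxybenzene | COc1cc(OC)cc(Oc2c(OC)cc(Oc3c(OC)cc(OC(C)(C)C)c(Br)c3OC)cc2OC)c1 | intermediate
16 | 2-bromo-4-[4-(3,5-dimethoxyphenoxy)-3,5-dimethoxyphenoxy]-3,5-dimethoxyphenol | COc1cc(OC)cc(Oc2c(OC)cc(Oc3c(OC)cc(O)c(Br)c3OC)cc2OC)c1 | intermediate
17 | 2-bromo-4-[4-(3,5-dihydroxyphenoxy)-3,5-dihydroxyphenoxy]benzene-1,3,5-triol | Oc1cc(O)cc(Oc2c(O)cc(Oc3c(O)cc(O)c(Br)c3O)cc2O)c1 | target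

**Step count and risks**

Total: 9 steps. Longest linear sequence: 7 steps (steps 1, 2, 3, 4, 7, 8, 9, from compound 1). The ring A/B arm adds steps 5 and 6.

Steps most likely to fail:

1. Step 3 (key step). The alkoxide may add to the aryne too slowly, so that the aryne is consumed by aryllithium 5 (biaryl formation) or by the amide, or aryllithium 7 may be protonated before the bromine source is added. The fallback makes the two bonds one after the other by known reactions. It sets out from bromide 2: palladium-catalysed C–O cross-coupling with NaOtBu (Pd(OAc)2, 2-di-tert-butylphosphino-2′,4′,6′-triisopropylbiphenyl, toluene, 100 °C) should give (4-tert-butoxy-2,6-dimethoxyphenoxy)tri(propan-2-yl)silane F1. Directed ortho-lithiation of F1 with sec-BuLi/TMEDA in THF at −78 °C should occur at the hydrogen flanked by the tert-butoxy and a methoxy group (C3 and C5 are equivalent by symmetry), giving the same aryllithium 7. Quenching with 1,2-dibromotetrachloroethane then returns the route at 8.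

2. Step 7. The flanked, electron-rich phenol 9 may be oxidised by divalent copper and air faster than it is arylated, and boronic acid 14 may be lost to protodeboronation or homocoupling. The fallback forms the ether without an oxidant. It sets out from bromide 11: bromine–lithium exchange (n-BuLi, THF, −78 °C, via aryllithium 12) and quenching with iodine should give 2-(3,5-dimethoxyphenoxy)-5-iodo-1,3-dimethoxybenzene F2. An Ullmann-type coupling of F2 with phenol 9 (copper iodide CuI, picolinic acid, K3PO4, DMSO, 90 °C, argon) returns the route at 15. The unhindered aryl iodide is expected to react with monovalent copper far faster than the bromide of 9, which is flanked by two alkoxy groups.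

3. Step 9. Demethylation may stop at mixed methyl ethers that cannot be separated from the product, and the free heptaphenol may degrade during aqueous work-up and chromatography through air oxidation or acid-promoted loss or migration of the ring C bromine once hydrogen bromide is released. The fallback avoids isolating the free polyphenol directly. It sets out from 16: after the BBr3 reaction the mixture is quenched with methanol at −78 °C, the volatiles are removed cold, and the residue is acetylated at once (Ac2O, pyridine, DMAP cat.) to give 2-bromo-4-[4-(3,5-diacetoxyphenoxy)-3,5-diacetoxyphenoxy]benzene-1,3,5-triyl triacetate F3. F3 should be stable to air and silica, so under-demethylated material can be separated and resubmitted. Brief methanolysis of F3 (K2CO3, degassed MeOH, 0 °C, argon, then acidification) returns the route at 17.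

**Further compounds**

F1 | step 3 | (4-tert-butoxy-2,6-dimethoxyphenoxy)tri(propan-2-yl)silane | COc1cc(OC(C)(C)C)cc(OC)c1O[Si](C(C)C)(C(C)C)C(C)C
F2 | step 7 | 2-(3,5-dimethoxyphenoxy)-5-iodo-1,3-dimethoxybenzene | COc1cc(OC)cc(Oc2c(OC)cc(I)cc2OC)c1
F3 | step 9 | 2-bromo-4-[4-(3,5-diacetoxyphenoxy)-3,5-diacetoxyphenoxy]benzene-1,3,5-triyl triacetate | CC(=O)Oc1cc(OC(C)=O)cc(Oc2c(OC(C)=O)cc(Oc3c(OC(C)=O)cc(OC(C)=O)c(Br)c3OC(C)=O)cc2OC(C)=O)c1
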